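**Retrosynthetic overview**

1. The meso trans,trans 3,3'-biflavanone is cut in both halves at the aryl–acyl bond C-4–C-4a (C-4'–C-4a'). Both pyranone rings are closed last, in one operation, from an open-chain meso bis(aryl ether) bis(Weinreb amide) that carries bromine on each future C-4a.
2. Enabling feature: in each half the carbonyl carbon C-4 lies three atoms (C-3, C-2, O-1) from ring-A carbon C-8a, whose ortho carbon C-4a (para to the 7-oxygen) can carry bromine and hence lithium. Attack of C-4a on C-4 therefore closes a six-membered ring, and the mirror symmetry of the meso chain makes the two closures the same event.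
3. The two ether bonds O-1–C-2 come from two separate Mitsunobu inversions with 5-(benzyloxy)-2-bromophenol, one before and one after the opening of a temporary γ-lactone. The lactone masks the second carbinol during the first etherification, so a free 1,4-diol never meets the Mitsunobu reagents.
4. The four contiguous stereocentres are set on that γ-lactone, which is not in the target: aldol–lactonisation of succinic anhydride with 4-(benzyloxy)benzaldehyde (2,3-trans), then a syn aldol addition trans to the ring substituent.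
5. Ring order: temporary lactone (made, then opened), then both chromanone rings together, then debenzylation.

Key step: step 7

Remark: the descriptors (2S,3R,2'R,3'S) describe the meso trans,trans isomer (the two flavanone halves are mirror images), so racemic intermediates suffice and are drawn as one enantiomer; 5-(benzyloxy)-2-bromophenol is taken as a purchasable starting material.

**Route**

Step 1
Reactants: 1 succinic anhydride; 2 4-(benzyloxy)benzaldehyde
Product: 3 rac-(2R,3R)-2-[4-(benzyloxy)phenyl]-5-oxooxolane-3-carboxylic acid (2,3-trans paraconic acid)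
Conditions: ZnCl2, Et3N, CH2Cl2, rt; then 1 M HCl; crystallisation
Reagents that add atoms: none
Why: ZnCl2/Et3N-mediated aldol addition of the anhydride enolate to the aldehyde and lactonisation of the aldolate (Fittig-type paraconic acid synthesis) should give the γ-lactone, and the reversible aldol step lets the two new centres settle in the more stable 2,3-trans arrangement.

Step 2
Reactants: 3 rac-(2R,3R)-2-[4-(benzyloxy)phenyl]-5-oxooxolane-3-carboxylic acid
Product: 4 rac-(2R,3R)-2-[4-(benzyloxy)phenyl]-N-methoxy-N-methyl-5-oxooxolane-3-carboxamide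
Conditions: MeNHOMe·HCl, EDC·HCl, HOBt (cat.), N-methylmorpholine, CH2Cl2, 0 °C to rt
Reagents that add atoms: N,O-dimethylhydroxylamine hydrochloride, CNOC.Cl
Why: Carbodiimide amide coupling turns the acid into the Weinreb amide that later accepts exactly one aryl nucleophile; the weak base avoids β-elimination and no stereocentre is touched.

Step 3
Reactants: 4 rac-(2R,3R)-2-[4-(benzyloxy)phenyl]-N-methoxy-N-methyl-5-oxooxolane-3-carboxamide; 2 4-(benzyloxy)benzaldehyde
Product: 7 rac-(2R,3R,4S)-2-[4-(benzyloxy)phenyl]-4-{(S)-[4-(benzyloxy)phenyl](hydroxy)methyl}-N-methoxy-N-methyl-5-oxooxolane-3-carboxamide, via lithium enolate 5 (not isolated), via zirconium enolate 6 (not isolated)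
Conditions: LiN(i-Pr)2 (LDA), THF, −78 °C; Cp2ZrCl2, −78 to −40 °C; then 2, −78 °C; H2O
Reagents that add atoms: none
Why: Kinetic deprotonation occurs at the lactone CH2, and the zirconium-enolate aldol addition should take place anti to the neighbouring carboxamide (3,4-trans) and with the syn simple diastereoselectivity that zirconium enolates show whatever the enolate geometry, so the new half acquires the mirror-image relative configuration of the lactone-bound half.

Step 4
Reactants: 7 rac-(2R,3R,4S)-2-[4-(benzyloxy)phenyl]-4-{(S)-[4-(benzyloxy)phenyl](hydroxy)methyl}-N-methoxy-N-methyl-5-oxooxolane-3-carboxamide; 8 5-(benzyloxy)-2-bromophenol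
Product: 9 rac-(2R,3R,4S)-4-{(R)-[5-(benzyloxy)-2-bromophenoxy][4-(benzyloxy)phenyl]methyl}-2-[4-(benzyloxy)phenyl]-N-methoxy-N-methyl-5-oxooxolane-3-carboxamide
Conditions: PPh3, DIAD, toluene, 0 °C to rt
Reagents that add atoms: none
Why: In this Mitsunobu etherification the acidic bromophenol displaces the activated benzylic oxygen in an SN2 process, so the exocyclic carbinol carbon is inverted from (S) to (R), and because the other carbinol oxygen is still tied up in the lactone, only one hydroxyl reacts and no cyclodehydration to a tetrahydrofuran can compete.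

Step 5
Reactants: 9 rac-(2R,3R,4S)-4-{(R)-[5-(benzyloxy)-2-bromophenoxy][4-(benzyloxy)phenyl]methyl}-2-[4-(benzyloxy)phenyl]-N-methoxy-N-methyl-5-oxooxolane-3-carboxamide
Product: 10 rac-(2R,3S)-2-{(R)-[4-(benzyloxy)phenyl](hydroxy)methyl}-3-{(R)-[5-(benzyloxy)-2-bromophenoxy][4-(benzyloxy)phenyl]methyl}-N1,N4-dimethoxy-N1,N4-dimethylbutanediamide
Conditions: AlMe3, MeNHOMe·HCl, CH2Cl2, 0 °C to rt; aq potassium sodium tartrate (KNaC4H4O6); used directly
Reagents that add atoms: N,O-dimethylhydroxylamine hydrochloride, CNOC.Cl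
Why: Aluminium-amide aminolysis of the lactone (Weinreb amide formation) opens the temporary ring at the acyl–oxygen bond, so all four stereocentres are retained, the aryl bromide and the ethers are untouched, and the second carbinol is set free only now.

Step 6
Reactants: 10 rac-(2R,3S)-2-{(R)-[4-(benzyloxy)phenyl](hydroxy)methyl}-3-{(R)-[5-(benzyloxy)-2-bromophenoxy][4-(benzyloxy)phenyl]methyl}-N1,N4-dimethoxy-N1,N4-dimethylbutanediamide; 8 5-(benzyloxy)-2-bromophenol
Product: 11 meso-(2R,3S)-2-{(S)-[5-(benzyloxy)-2-bromophenoxy][4-(benzyloxy)phenyl]methyl}-3-{(R)-[5-(benzyloxy)-2-bromophenoxy][4-(benzyloxy)phenyl]methyl}-N1,N4-dimethoxy-N1,N4-dimethylbutanediamide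
Conditions: PPh3, DIAD, toluene/THF, −20 °C to rt
Reagents that add atoms: none
Why: A second Mitsunobu etherification inverts the remaining carbinol carbon from (R) to (S) by SN2 displacement with the bromophenol, which makes the two halves mirror images (meso) and gives each half the ether/amide arrangement that corresponds to a 2,3-trans chromanone.

Step 7
Reactants: 11 meso-(2R,3S)-2-{(S)-[5-(benzyloxy)-2-bromophenoxy][4-(benzyloxy)phenyl]methyl}-3-{(R)-[5-(benzyloxy)-2-bromophenoxy][4-(benzyloxy)phenyl]methyl}-N1,N4-dimethoxy-N1,N4-dimethylbutanediamide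
Product: 14 meso-(2S,3R,2'R,3'S)-7,7'-bis(benzyloxy)-2,2'-bis[4-(benzyloxy)phenyl]-[3,3'-bichromane]-4,4'-dione, via bis(aryllithium) 12 (not isolated), via dilithium bis(hemiaminal alkoxide) 13 (not isolated)
Conditions: t-BuLi (4.1 equiv), THF, −78 to −40 °C; then 1 M HCl
Reagents that add atoms: none
Why: Twofold bromine–lithium exchange gives 12, and each carbanion at C-4a attacks the Weinreb carbonyl C-4 three atoms away to give the chelated tetrahedral species 13, which releases the two ketones only on acidic work-up, so neither over-addition nor enolisation at C-3 of a formed ketone can occur before the quench. The closest known reaction type is the Parham cyclisation (aryl bromide, alkyllithium, internal Weinreb amide as acyl acceptor), a known way to benzo-fused cyclic ketones including chroman-4-ones; here it is run twice on one meso chain. Each pyranone ring closes in the 6-exo-trig mode. No stereocentre is made or broken: C-2/C-2' keep the configuration set by the two Mitsunobu inversions and C-3/C-3' that set on the lactone, and together these already are the 2,3-trans arrangement in both halves. The step needs exchange and carbonyl attack to outrun deprotonation at C-3 (which would expel the aryloxide) and attack on the more distant amide (a seven-membered ring); fast exchange at −78 °C, lithium coordination by the nearby Weinreb amide and the six- over seven-membered transition state should secure this, while the bromine position allows only the 7-oxygenated chromanone.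

Step 8
Reactants: 14 meso-(2S,3R,2'R,3'S)-7,7'-bis(benzyloxy)-2,2'-bis[4-(benzyloxy)phenyl]-[3,3'-bichromane]-4,4'-dione
Product: 15 (2S,3R,2'R,3'S)-7,7'-dihydroxy-2,2'-bis(4-hydroxyphenyl)-[3,3'-bichromane]-4,4'-dione (CNP0231820.1)
Conditions: H2 (1 atm), Pd/C, EtOAc/MeOH, rt
Reagents that add atoms: none
Why: Catalytic hydrogenolysis cleaves the four benzyl ethers under neutral conditions, which avoids base-induced opening of the flavanone rings and should leave all four stereocentres untouched.

**Compound list**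

1 | succinic anhydride | O=C1CCC(=O)O1 | starting material
2 | 4-(benzyloxy)benzaldehyde | O=Cc1ccc(OCc2ccccc2)cc1 | starting material
3 | rac-(2R,3R)-2-[4-(benzyloxy)phenyl]-5-oxooxolane-3-carboxylic acid | O=C1C[C@@H](C(=O)O)[C@H](c2ccc(OCc3ccccc3)cc2)O1 | intermediate
4 | rac-(2R,3R)-2-[4-(benzyloxy)phenyl]-N-methoxy-N-methyl-5-oxooxolane-3-carboxamide | O=C1C[C@@H](C(=O)N(C)OC)[C@H](c2ccc(OCc3ccccc3)cc2)O1 | intermediate
5 | lithium enolate of 4 (lactone carbonyl O-lithiated) | [Li]OC1=C[C@@H](C(=O)N(C)OC)[C@H](c2ccc(OCc3ccccc3)cc2)O1 | intermediate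
6 | chlorobis(cyclopentadienyl)zirconium enolate of 4 | Cl[Zr](OC1=C[C@@H](C(=O)N(C)OC)[C@H](c2ccc(OCc3ccccc3)cc2)O1)(C1C=CC=C1)C1C=CC=C1 | intermediate
7 | rac-(2R,3R,4S)-2-[4-(benzyloxy)phenyl]-4-{(S)-[4-(benzyloxy)phenyl](hydroxy)methyl}-N-methoxy-N-methyl-5-oxooxolane-3-carboxamide | O=C1[C@H]([C@H](O)c2ccc(OCc3ccccc3)cc2)[C@@H](C(=O)N(C)OC)[C@H](c2ccc(OCc3ccccc3)cc2)O1 | intermediate
8 | 5-(benzyloxy)-2-bromophenol | Oc1cc(OCc2ccccc2)ccc1Br | starting material
9 | rac-(2R,3R,4S)-4-{(R)-[5-(benzyloxy)-2-bromophenoxy][4-(benzyloxy)phenyl]methyl}-2-[4-(benzyloxy)phenyl]-N-methoxy-N-methyl-5-oxooxolane-3-carboxamide | O=C1[C@H]([C@@H](Oc2cc(OCc3ccccc3)ccc2Br)c2ccc(OCc3ccccc3)cc2)[C@@H](C(=O)N(C)OC)[C@H](c2ccc(OCc3ccccc3)cc2)O1 | intermediate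
10 | rac-(2R,3S)-2-{(R)-[4-(benzyloxy)phenyl](hydroxy)methyl}-3-{(R)-[5-(benzyloxy)-2-bromophenoxy][4-(benzyloxy)phenyl]methyl}-N1,N4-dimethoxy-N1,N4-dimethylbutanediamide | CON(C)C(=O)[C@@H]([C@@H](O)c1ccc(OCc2ccccc2)cc1)[C@H](C(=O)N(C)OC)[C@@H](Oc1cc(OCc2ccccc2)ccc1Br)c1ccc(OCc2ccccc2)cc1 | intermediate
11 | meso-(2R,3S)-2-{(S)-[5-(benzyloxy)-2-bromophenoxy][4-(benzyloxy)phenyl]methyl}-3-{(R)-[5-(benzyloxy)-2-bromophenoxy][4-(benzyloxy)phenyl]methyl}-N1,N4-dimethoxy-N1,N4-dimethylbutanediamide | CON(C)C(=O)[C@@H]([C@H](Oc1cc(OCc2ccccc2)ccc1Br)c1ccc(OCc2ccccc2)cc1)[C@H](C(=O)N(C)OC)[C@@H](Oc1cc(OCc2ccccc2)ccc1Br)c1ccc(OCc2ccccc2)cc1 | intermediate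
12 | bis(aryllithium) of 11 (both bromines replaced by lithium) | CON(C)C(=O)[C@@H]([C@H](Oc1cc(OCc2ccccc2)ccc1[Li])c1ccc(OCc2ccccc2)cc1)[C@H](C(=O)N(C)OC)[C@@H](Oc1cc(OCc2ccccc2)ccc1[Li])c1ccc(OCc2ccccc2)cc1 | intermediate
13 | dilithium bis(hemiaminal alkoxide): both rings closed, each C-4 bearing OLi and N(OMe)Me (C-4 configuration undefined) | CON(C)C1(O[Li])c2ccc(OCc3ccccc3)cc2O[C@H](c2ccc(OCc3ccccc3)cc2)[C@H]1[C@@H]1C(O[Li])(N(C)OC)c2ccc(OCc3ccccc3)cc2O[C@H]1c1ccc(OCc2ccccc2)cc1 | intermediate
14 | meso-(2S,3R,2'R,3'S)-7,7'-bis(benzyloxy)-2,2'-bis[4-(benzyloxy)phenyl]-[3,3'-bichromane]-4,4'-dione | O=C1c2ccc(OCc3ccccc3)cc2O[C@H](c2ccc(OCc3ccccc3)cc2)[C@H]1[C@@H]1C(=O)c2ccc(OCc3ccccc3)cc2O[C@H]1c1ccc(OCc2ccccc2)cc1 | intermediate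
15 | (2S,3R,2'R,3'S)-7,7'-dihydroxy-2,2'-bis(4-hydroxyphenyl)-[3,3'-bichromane]-4,4'-dione | O=C1c2ccc(O)cc2O[C@H](c2ccc(O)cc2)[C@H]1[C@@H]1C(=O)c2ccc(O)cc2O[C@H]1c1ccc(O)cc1 | target

Total step count: 8
Longest linear sequence: 8 steps (1 and 2 to 15)

**Steps most likely to fail**

Step 7 (double cyclisation). The aryllithium may act as a base at C-3 (expelling the aryloxide) or at the benzylic C-2–H, or the second exchange may lag so that only one ring closes. The fallback sets out from 11 and returns at 14. Reduction of both Weinreb amides (i-Bu2AlH, THF, −78 °C) should give the dialdehyde meso-(2R,3S)-2-{(S)-[5-(benzyloxy)-2-bromophenoxy][4-(benzyloxy)phenyl]methyl}-3-{(R)-[5-(benzyloxy)-2-bromophenoxy][4-(benzyloxy)phenyl]methyl}butanedial F1, used crude. A twofold intramolecular Nozaki–Hiyama–Kishi arylation (CrCl2, divalent chromium, in excess; catalytic NiCl2; DMF, rt to 50 °C) then joins each C-4a to its aldehyde carbon under non-basic conditions; aryl bromides are slower partners than iodides, so the nickel loading and the temperature would be raised as needed. It should give 7,7'-bis(benzyloxy)-2,2'-bis[4-(benzyloxy)phenyl]-[3,3'-bichromane]-4,4'-diol F2 (C-2, C-3, C-2', C-3' as in 14; carbinol configuration undefined). Dess–Martin oxidation of both carbinols (CH2Cl2, NaHCO3, rt) gives 14.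

Step 6 (second Mitsunobu etherification). The γ-hydroxy amide may relactonise before it is activated, the activated carbinol may be captured by the γ-amide oxygen instead of the phenol, or the p-alkoxybenzylic centre may ionise or eliminate, so the clean inversion would be lost. The fallback sets out from 10 and returns at 11, and it turns the internal capture into the inverting step. Treatment of 10 with PPh3 and DIAD without the phenol (THF, 0 °C) lets the γ-amide oxygen displace the activated oxygen intramolecularly with inversion (5-exo-tet); aqueous hydrolysis of the cyclic imidate salt should give the 2,3-cis lactone rac-(2S,3R,4S)-4-{(R)-[5-(benzyloxy)-2-bromophenoxy][4-(benzyloxy)phenyl]methyl}-2-[4-(benzyloxy)phenyl]-N-methoxy-N-methyl-5-oxooxolane-3-carboxamide F3. Aminolysis as in step 5 (AlMe3, MeNHOMe·HCl, CH2Cl2) opens it to the carbinol epimer of 10, rac-(2R,3S)-2-{(S)-[4-(benzyloxy)phenyl](hydroxy)methyl}-3-{(R)-[5-(benzyloxy)-2-bromophenoxy][4-(benzyloxy)phenyl]methyl}-N1,N4-dimethoxy-N1,N4-dimethylbutanediamide F4. Copper-catalysed Chan–Lam O-arylation with potassium [5-(benzyloxy)-2-bromophenyl]trifluoroborate (Cu(OAc)2·H2O, DMAP, 4 Å molecular sieves, O2, CH2Cl2, rt) forms the aryl–oxygen bond with retention at carbon, so no substitution at the benzylic centre is needed, and gives 11.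

Step 4 (first Mitsunobu etherification). The activated β-hydroxy lactone may dehydrate to the α-benzylidene lactone, or the benzylic centre may ionise so that inversion is only partial. The fallback sets out from 4 and returns at 9; it sets the carbinol configuration in the aldol step and then forms the ether with retention. An anti-selective boron aldol reaction (c-Hex2BOTf, Et3N, CH2Cl2, −78 °C; then 2; pH 7 buffer, H2O2), in which the ring-fixed E enolate reacts through a chair transition state on the face anti to the carboxamide, should give the carbinol epimer of 7, rac-(2R,3R,4S)-2-[4-(benzyloxy)phenyl]-4-{(R)-[4-(benzyloxy)phenyl](hydroxy)methyl}-N-methoxy-N-methyl-5-oxooxolane-3-carboxamide F5. Chan–Lam O-arylation with potassium [5-(benzyloxy)-2-bromophenyl]trifluoroborate (Cu(OAc)2·H2O, DMAP, 4 Å molecular sieves, O2, CH2Cl2, rt) under near-neutral conditions, which should spare the retro-aldol-prone adduct, proceeds with retention at carbon and gives 9.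

**Further compounds**

F1 | step 7 | meso-(2R,3S)-2-{(S)-[5-(benzyloxy)-2-bromophenoxy][4-(benzyloxy)phenyl]methyl}-3-{(R)-[5-(benzyloxy)-2-bromophenoxy][4-(benzyloxy)phenyl]methyl}butanedial | O=C[C@@H]([C@H](Oc1cc(OCc2ccccc2)ccc1Br)c1ccc(OCc2ccccc2)cc1)[C@H](C=O)[C@@H](Oc1cc(OCc2ccccc2)ccc1Br)c1ccc(OCc2ccccc2)cc1
F2 | step 7 | 7,7'-bis(benzyloxy)-2,2'-bis[4-(benzyloxy)phenyl]-[3,3'-bichromane]-4,4'-diol (C-2, C-3, C-2', C-3' as in 14; C-4, C-4' undefined) | OC1c2ccc(OCc3ccccc3)cc2O[C@H](c2ccc(OCc3ccccc3)cc2)[C@H]1[C@@H]1C(O)c2ccc(OCc3ccccc3)cc2O[C@H]1c1ccc(OCc2ccccc2)cc1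
F3 | step 6 | rac-(2S,3R,4S)-4-{(R)-[5-(benzyloxy)-2-bromophenoxy][4-(benzyloxy)phenyl]methyl}-2-[4-(benzyloxy)phenyl]-N-methoxy-N-methyl-5-oxooxolane-3-carboxamide | O=C1[C@H]([C@@H](Oc2cc(OCc3ccccc3)ccc2Br)c2ccc(OCc3ccccc3)cc2)[C@@H](C(=O)N(C)OC)[C@@H](c2ccc(OCc3ccccc3)cc2)O1
F4 | step 6 | rac-(2R,3S)-2-{(S)-[4-(benzyloxy)phenyl](hydroxy)methyl}-3-{(R)-[5-(benzyloxy)-2-bromophenoxy][4-(benzyloxy)phenyl]methyl}-N1,N4-dimethoxy-N1,N4-dimethylbutanediamide | CON(C)C(=O)[C@@H]([C@H](O)c1ccc(OCc2ccccc2)cc1)[C@H](C(=O)N(C)OC)[C@@H](Oc1cc(OCc2ccccc2)ccc1Br)c1ccc(OCc2ccccc2)cc1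
F5 | step 4 | rac-(2R,3R,4S)-2-[4-(benzyloxy)phenyl]-4-{(R)-[4-(benzyloxy)phenyl](hydroxy)methyl}-N-methoxy-N-methyl-5-oxooxolane-3-carboxamide | O=C1[C@H]([C@@H](O)c2ccc(OCc3ccccc3)cc2)[C@@H](C(=O)N(C)OC)[C@H](c2ccc(OCc3ccccc3)cc2)O1
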